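## Retrosynthetic overview

1. Target ⇐ chloride O-demethylation of its C7 methyl enol ether ⇐ palladium-catalysed, ligand-controlled para-dearomative prenylation of the ring-opened phenoxide (creates the C8 quaternary centre; proposed new method).
2. Lavandulyl group ⇐ Negishi coupling of the tricyclic aryl bromide with (S)-lavandulylzinc iodide, made from 3-methylbut-3-enoic acid and prenyl bromide by enantioselective α-alkylation.
3. cis-(2R,3S)-Chromanone ring ⇐ C8 tigloylation with ortho-demethylation, then quinine-catalysed oxa-Michael closure on the dihydrocoumarin.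
4. Dihydrocoumarin lactone (third ring oxygen plus masked hexanoic acid arm) ⇐ Baeyer–Villiger ring expansion of (3R)-4,6-dimethoxy-3-propylindan-1-one, the key step ⇐ Friedel–Crafts closure of the (R)-3-arylhexanoic acid, obtained by asymmetric hydrogenation of the ring-opened, O-methylated 7-hydroxy-4-propylcoumarin (resorcinol + hex-2-ynoic acid).
5. Ring order: coumarin ring (made, then opened) → indanone five-membered ring → six-membered lactone by ring expansion → chromanone ring → lactone opened and carbocycle dearomatised last.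

Assumption: CNP0266113.2 is exactly the stereoisomer drawn by the given SMILES, and the sense of induction of each chiral catalyst or reagent on the substrates of steps 3, 7 and 9 is taken by analogy; where it proves opposite, the antipode (quinidine for quinine) is used.

## Route

Step 1
Reactants: 1 resorcinol; 2 hex-2-ynoic acid
Product: 3 7-hydroxy-4-propyl-2H-chromen-2-one
Conditions: Pd(OAc)2 (3 mol%), TFA/CH2Cl2, rt
Reagents that add atoms: none
Why: Pechmann-type coumarin synthesis by palladium-catalysed trans-hydroarylation of the ynoic acid at resorcinol C4 (para to one OH) followed by lactonisation; no stereocentre is formed.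

Step 2
Reactants: 3 7-hydroxy-4-propyl-2H-chromen-2-one
Product: 5 (2Z)-3-(2,4-dimethoxyphenyl)hex-2-enoic acid, via methyl ester 4 (not isolated)
Conditions: KOH, MeI, DMSO, rt; then aq. KOH, 60 °C; HCl
Reagents that add atoms: iodomethane, CI; potassium hydroxide, [K+].[OH-]
Why: Hydroxide opens the coumarin to the (Z)-coumarinate, exhaustive Williamson O-methylation traps both phenoxides (and the carboxylate as ester 4) and saponification returns the acid, so the Z geometry imposed by the former ring is kept and both phenols are masked for the acid and peracid steps ahead.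

Step 3
Reactants: 5 (2Z)-3-(2,4-dimethoxyphenyl)hex-2-enoic acid
Product: 6 (3R)-3-(2,4-dimethoxyphenyl)hexanoic acid
Conditions: Ru(OAc)2[(S)-BINAP] (1 mol%), H2 (60 bar), MeOH, 40 °C
Reagents that add atoms: none
Why: Carboxylate-directed asymmetric hydrogenation (Noyori type) of a geometrically pure β,β-disubstituted acrylic acid, in which the BINAP enantiomer selects the olefin face and sets the benzylic stereocentre as R (ee raised by one crystallisation of 7 if needed).

Step 4
Reactants: 6 (3R)-3-(2,4-dimethoxyphenyl)hexanoic acid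
Product: 7 (3R)-4,6-dimethoxy-3-propyl-2,3-dihydro-1H-inden-1-one
Conditions: PPA, 85 °C
Reagents that add atoms: none
Why: Intramolecular Friedel–Crafts acylation closes the five-membered ring on the only ortho carbon within reach (the other carries OMe), as known for 3-(2-methoxyaryl)propanoic acids giving 4-methoxyindan-1-ones; the stereocentre is not involved.

Step 5
Reactants: 7 (3R)-4,6-dimethoxy-3-propyl-2,3-dihydro-1H-inden-1-one
Product: 8 (4R)-5,7-dimethoxy-4-propyl-3,4-dihydro-2H-chromen-2-one
Conditions: mCPBA, CF3CO2H (cat.), CH2Cl2, 0 °C → rt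
Reagents that add atoms: mCPBA (3-chloroperoxybenzoic acid), O=C(OO)c1cccc(Cl)c1
Why: Baeyer–Villiger ring expansion, the key step: in the Criegee intermediate the aryl carbon migrates in preference to the primary CH2 (1,2-shift from carbon to oxygen), inserting oxygen between C1 and C7a, so the indanone becomes the six-membered lactone and the benzene ring gains its third oxygen in the 1,3,5 pattern with the acid arm masked; C4 is untouched.

Step 6
Reactants: 8 (4R)-5,7-dimethoxy-4-propyl-3,4-dihydro-2H-chromen-2-one; 9 tigloyl chloride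
Product: 11 (4R)-7-hydroxy-5-methoxy-8-[(2E)-2-methylbut-2-enoyl]-4-propyl-3,4-dihydro-2H-chromen-2-one, via dimethoxy aryl ketone 10 (not isolated)
Conditions: AlCl3 (3.5 equiv), ClCH2CH2Cl, 0 → 40 °C; cold 1 M HCl
Reagents that add atoms: none
Why: Friedel–Crafts acylation goes to C8 (para to 5-OMe and less hindered than C6 between two OMe groups), and AlCl3 then cleaves only the OMe ortho to the new ketone through the six-membered chelate, unveiling the one phenol that can cyclise while the remaining 5-OMe locks the lactone against translactonisation.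

Step 7
Reactants: 11 (4R)-7-hydroxy-5-methoxy-8-[(2E)-2-methylbut-2-enoyl]-4-propyl-3,4-dihydro-2H-chromen-2-one
Product: 12 (4R,8R,9S)-5-methoxy-8,9-dimethyl-4-propyl-3,4,8,9-tetrahydro-2H,10H-pyrano[2,3-f]chromene-2,10-dione
Conditions: (−)-quinine (20 mol%), PhCl, 15 °C
Reagents that add atoms: none
Why: Cinchona-alkaloid-catalysed intramolecular oxa-Michael addition, in which the catalyst delivers the phenol to one face of the tigloyl β-carbon (sets the O–CH centre C8 as R) and kinetic protonation of the enol anti to the new methyl gives the cis isomer (sets C9 as S), catalyst control overriding the remote C4 centre.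

Step 8
Reactants: 12 (4R,8R,9S)-5-methoxy-8,9-dimethyl-4-propyl-3,4,8,9-tetrahydro-2H,10H-pyrano[2,3-f]chromene-2,10-dione
Product: 13 (4R,8R,9S)-6-bromo-5-methoxy-8,9-dimethyl-4-propyl-3,4,8,9-tetrahydro-2H,10H-pyrano[2,3-f]chromene-2,10-dione
Conditions: NBS, MeCN, 0 °C
Reagents that add atoms: N-bromosuccinimide, O=C1CCC(=O)N1Br
Why: Electrophilic aromatic bromination at the single remaining ring C–H, which is activated by two ortho alkoxy groups; no stereocentre is affected.

Step 9
Reactants: 14 3-methylbut-3-enoic acid; 15 prenyl bromide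
Product: 16 (2S)-5-methyl-2-(prop-1-en-2-yl)hex-4-enoic acid [(S)-lavandulic acid]
Conditions: N,N'-bis[(R)-1-phenyl-2-(piperidin-1-yl)ethyl]propane-1,3-diamine (1.05 equiv), n-BuLi (4 equiv), THF, 0 °C; then 15, −78 °C; HCl work-up
Reagents that add atoms: none
Why: Enantioselective α-alkylation of the dienediolate of 14 held in a mixed aggregate with the chiral dilithium amide (traceless-auxiliary alkylation; the amine is recovered by extraction), α-attack giving the deconjugated lavandulyl skeleton and the amide enantiomer setting the S centre.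

Step 10
Reactants: 16 (S)-lavandulic acid
Product: 17 (2S)-5-methyl-2-(prop-1-en-2-yl)hex-4-en-1-ol [(S)-lavandulol]
Conditions: LiAlH4, Et2O, 0 °C
Reagents that add atoms: none
Why: Hydride reduction of the carboxylic acid to the primary alcohol under non-enolising conditions, so the allylic stereocentre is retained.

Step 11
Reactants: 17 (S)-lavandulol
Product: 18 (3S)-3-(iodomethyl)-2,6-dimethylhepta-1,5-diene [(S)-lavandulyl iodide]
Conditions: I2, PPh3, imidazole, CH2Cl2, 0 °C
Reagents that add atoms: iodine, II
Why: Appel-type iodination of the primary alcohol by SN2 at CH2, leaving the adjacent stereocentre untouched.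

Step 12
Reactants: 13 the aryl bromide; 18 (S)-lavandulyl iodide
Product: 20 (4R,8R,9S)-5-methoxy-8,9-dimethyl-6-[(2R)-5-methyl-2-(prop-1-en-2-yl)hex-4-en-1-yl]-4-propyl-3,4,8,9-tetrahydro-2H,10H-pyrano[2,3-f]chromene-2,10-dione, via (S)-lavandulylzinc iodide 19 (not isolated)
Conditions: 18, Zn dust, LiCl, THF, 40 °C; then 13, Pd(OAc)2 (5 mol%), SPhos (10 mol%), THF/NMP, 50 °C
Reagents that add atoms: none
Why: Negishi coupling, in which zinc inserts into the C–I bond and the primary alkylzinc couples with the hindered, electron-rich aryl bromide under Pd/SPhos, whose fast reductive elimination outruns β-hydride elimination, so the β stereocentre is carried over unchanged (its CIP label becomes R only because the priorities change).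

Step 13
Reactants: 20 the lavandulyl tricyclic lactone; 21 prenyl chloride
Product: 23 (3R)-3-[(2R,3S,8S)-7-methoxy-2,3-dimethyl-8-[(2R)-5-methyl-2-(prop-1-en-2-yl)hex-4-en-1-yl]-8-(3-methylbut-2-en-1-yl)-4,5-dioxo-3,4,5,8-tetrahydro-2H-chromen-6-yl]hexanoic acid, via ring-opened hydroxy acid 22 (not isolated)
Conditions: LiOH·H2O (2.1 equiv), THF/H2O, 0 °C → rt; concentrate and dry (toluene); then Pd2(dba)3 (2.5 mol%), DACH-phenyl Trost ligand (7.5 mol%, the enantiomer that gives 8S in 23), 21 (1.2 equiv), THF/DMF, −20 → 0 °C; dilute HCl to pH 4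
Reagents that add atoms: lithium hydroxide, [Li+].[OH-]
Why: Proposed new method: after saponification of the aryl lactone, zerovalent palladium ionises prenyl chloride to a (1,1-dimethylallyl)palladium cation held in the chiral pocket of the Trost bisphosphine; O-prenylation of the carboxylate and of the chelated C5 phenoxide is reversible under palladium, so the lithium 2-acylphenoxide is funnelled to irreversible C-attack through its para carbon C8 (flanked by two O-bearing carbons, whereas the ortho carbons carry the branched acid arm and the acyl group) at the unsubstituted allyl terminus, giving the linear prenyl group and a quaternary centre whose configuration is set by the ligand because the two faces of the flat phenoxide differ only through remote stereocentres; the closest known reaction types are the Tsuji–Trost asymmetric allylic dearomatisation of naphthols and phenols (ortho-selective, allyl or cinnamyl donors) and the achiral palladium-catalysed dearomative allylation of acylphloroglucinols, whereas a para-selective, ligand-controlled linear prenylation of a hexasubstituted phenoxide has not been shown (the descriptor 8S of 23 is the spatial arrangement of 8R in 24, since C7 and C8a exchange priority).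

Step 14
Reactants: 23 the C7 methyl enol ether
Product: 24 CNP0266113.2, (3R)-3-[(2R,3S,8R)-5-hydroxy-2,3-dimethyl-8-[(2R)-5-methyl-2-(prop-1-en-2-yl)hex-4-en-1-yl]-8-(3-methylbut-2-en-1-yl)-4,7-dioxo-3,4,7,8-tetrahydro-2H-chromen-6-yl]hexanoic acid
Conditions: LiCl, DMSO, 90 °C; then dilute HCl
Reagents that add atoms: none
Why: SN2 O-demethylation of the vinylogous methyl ester by chloride (Krapcho-type, the usual end-game for O-methylated polyprenylated acylphloroglucinols) releases the stabilised triketone enolate and, on protonation, the hydrogen-bonded enol form of 24, without touching the secondary alkyl–O bond of the chromanone ring or any stereocentre.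

## Compound list

1 | resorcinol (benzene-1,3-diol) | Oc1cccc(O)c1 | starting material
2 | hex-2-ynoic acid | CCCC#CC(=O)O | starting material
3 | 7-hydroxy-4-propyl-2H-chromen-2-one | CCCC1=CC(=O)Oc2cc(O)ccc12 | intermediate
4 | methyl (2Z)-3-(2,4-dimethoxyphenyl)hex-2-enoate | CCC/C(=C/C(=O)OC)c1ccc(OC)cc1OC | intermediate
5 | (2Z)-3-(2,4-dimethoxyphenyl)hex-2-enoic acid | CCC/C(=C/C(=O)O)c1ccc(OC)cc1OC | intermediate
6 | (3R)-3-(2,4-dimethoxyphenyl)hexanoic acid | CCC[C@H](CC(=O)O)c1ccc(OC)cc1OC | intermediate
7 | (3R)-4,6-dimethoxy-3-propyl-2,3-dihydro-1H-inden-1-one | CCC[C@@H]1CC(=O)c2cc(OC)cc(OC)c12 | intermediate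
8 | (4R)-5,7-dimethoxy-4-propyl-3,4-dihydro-2H-chromen-2-one | CCC[C@@H]1CC(=O)Oc2cc(OC)cc(OC)c12 | intermediate
9 | tigloyl chloride, (2E)-2-methylbut-2-enoyl chloride | C/C=C(\C)C(=O)Cl | starting material
10 | (4R)-5,7-dimethoxy-8-[(2E)-2-methylbut-2-enoyl]-4-propyl-3,4-dihydro-2H-chromen-2-one | CCC[C@@H]1CC(=O)Oc2c(C(=O)/C(C)=C/C)c(OC)cc(OC)c12 | intermediate
11 | (4R)-7-hydroxy-5-methoxy-8-[(2E)-2-methylbut-2-enoyl]-4-propyl-3,4-dihydro-2H-chromen-2-one | CCC[C@@H]1CC(=O)Oc2c(C(=O)/C(C)=C/C)c(O)cc(OC)c12 | intermediate
12 | (4R,8R,9S)-5-methoxy-8,9-dimethyl-4-propyl-3,4,8,9-tetrahydro-2H,10H-pyrano[2,3-f]chromene-2,10-dione (cis-2,3-dimethylchroman-4-one ring closed from O7 onto the tigloyl group at C8 of the dihydrocoumarin) | CCC[C@@H]1CC(=O)Oc2c3C(=O)[C@@H](C)[C@@H](C)Oc3cc(OC)c12 | intermediate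
13 | (4R,8R,9S)-6-bromo-5-methoxy-8,9-dimethyl-4-propyl-3,4,8,9-tetrahydro-2H,10H-pyrano[2,3-f]chromene-2,10-dione | CCC[C@@H]1CC(=O)Oc2c3C(=O)[C@@H](C)[C@@H](C)Oc3c(Br)c(OC)c12 | intermediate
14 | 3-methylbut-3-enoic acid | C=C(C)CC(=O)O | starting material
15 | prenyl bromide (1-bromo-3-methylbut-2-ene) | CC(C)=CCBr | starting material
16 | (S)-lavandulic acid, (2S)-5-methyl-2-(prop-1-en-2-yl)hex-4-enoic acid | C=C(C)[C@H](CC=C(C)C)C(=O)O | intermediate
17 | (S)-lavandulol, (2S)-5-methyl-2-(prop-1-en-2-yl)hex-4-en-1-ol | C=C(C)[C@H](CC=C(C)C)CO | intermediate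
18 | (S)-lavandulyl iodide, (3S)-3-(iodomethyl)-2,6-dimethylhepta-1,5-diene | C=C(C)[C@H](CC=C(C)C)CI | intermediate
19 | (S)-lavandulylzinc iodide | C=C(C)[C@H](CC=C(C)C)C[Zn]I | intermediate
20 | (4R,8R,9S)-5-methoxy-8,9-dimethyl-6-[(2R)-5-methyl-2-(prop-1-en-2-yl)hex-4-en-1-yl]-4-propyl-3,4,8,9-tetrahydro-2H,10H-pyrano[2,3-f]chromene-2,10-dione | CCC[C@@H]1CC(=O)Oc2c3C(=O)[C@@H](C)[C@@H](C)Oc3c(C[C@@H](CC=C(C)C)C(C)=C)c(OC)c12 | intermediate
21 | prenyl chloride (1-chloro-3-methylbut-2-ene) | CC(C)=CCCl | starting material
22 | (3R)-3-[(2R,3S)-5-hydroxy-7-methoxy-2,3-dimethyl-8-[(2R)-5-methyl-2-(prop-1-en-2-yl)hex-4-en-1-yl]-4-oxo-3,4-dihydro-2H-chromen-6-yl]hexanoic acid | CCC[C@H](CC(=O)O)c1c(O)c2C(=O)[C@@H](C)[C@@H](C)Oc2c(C[C@@H](CC=C(C)C)C(C)=C)c1OC | intermediate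
23 | (3R)-3-[(2R,3S,8S)-7-methoxy-2,3-dimethyl-8-[(2R)-5-methyl-2-(prop-1-en-2-yl)hex-4-en-1-yl]-8-(3-methylbut-2-en-1-yl)-4,5-dioxo-3,4,5,8-tetrahydro-2H-chromen-6-yl]hexanoic acid (C7 methyl enol ether of 24) | C=C(C)[C@H](CC=C(C)C)C[C@@]1(CC=C(C)C)C(OC)=C([C@H](CCC)CC(=O)O)C(=O)C2=C1O[C@H](C)[C@H](C)C2=O | intermediate
24 | CNP0266113.2, (3R)-3-[(2R,3S,8R)-5-hydroxy-2,3-dimethyl-8-[(2R)-5-methyl-2-(prop-1-en-2-yl)hex-4-en-1-yl]-8-(3-methylbut-2-en-1-yl)-4,7-dioxo-3,4,7,8-tetrahydro-2H-chromen-6-yl]hexanoic acid | C=C(C)[C@H](CC=C(C)C)C[C@@]1(CC=C(C)C)C(=O)C([C@H](CCC)CC(=O)O)=C(O)C2=C1O[C@H](C)[C@H](C)C2=O | target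

## Step count and risks

Total steps: 14. Longest linear sequence: 11 (steps 1–8, 12, 13, 14); the lavandulyl branch (steps 9–11) joins at step 12.

Steps most likely to fail:

Step 13 (the proposed new step). Risks are O- versus C-prenylation, attack at an ortho carbon or at the substituted allyl terminus, and an insufficient ligand-induced preference at C8. The fallback uses known chemistry and sets out from 20. The lactone is opened with aqueous LiOH as before, and the resulting phenoxide is C-prenylated in the classical, uncatalysed way with prenyl bromide 15 in aqueous LiOH/THF at 0 °C (the base-mediated dearomative gem-prenylation used for lupulone-type acylphloroglucinols). Any prenyl ester is cleaved by the hydroxide present. This gives 23 together with its C8 epimer, 8-epi-23 F1, in roughly equal amounts. The two are separated by preparative HPLC, and the route is rejoined at 23.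

Step 4. The acylium ion may instead be captured by the ortho methoxy oxygen (demethylative lactonisation), or may acylate the activated positions of a second molecule. The fallback sets out from 6 and turns the first of these side reactions into the route. BBr3 removes both methyl groups and the hydroxy acid lactonises on work-up to (4R)-7-hydroxy-4-propyl-3,4-dihydro-2H-chromen-2-one F2. A Fries-type acyl shift (AlCl3/NaCl melt or neat TfOH) then moves the acyl group from oxygen to the only ring carbon the tether can reach, contracting the lactone to (3R)-4,6-dihydroxy-3-propyl-2,3-dihydro-1H-inden-1-one F3. Re-methylation (MeI, K2CO3, acetone) returns to the route at 7.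

Step 12. Oxidative addition to the di-ortho-alkoxy aryl bromide may be slow, and β-hydride elimination or protodezincation may take over. The fallback sets out from 18 and 13 and replaces the organozinc by a boron nucleophile. Iodine–lithium exchange (t-BuLi, Et2O, −78 °C) gives (S)-lavandulyllithium F4, which is trapped with i-PrOBpin as the (S)-lavandulyl pinacol boronate F5. A B-alkyl Suzuki–Miyaura coupling of F5 with 13 (Pd(OAc)2, RuPhos, K3PO4, toluene/H2O, 80 °C; acidic work-up re-closes any opened lactone) returns to the route at 20.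

Further compounds
F1 | step 13 | 8-epi-23, (3R)-3-[(2R,3S,8R)-7-methoxy-2,3-dimethyl-8-[(2R)-5-methyl-2-(prop-1-en-2-yl)hex-4-en-1-yl]-8-(3-methylbut-2-en-1-yl)-4,5-dioxo-3,4,5,8-tetrahydro-2H-chromen-6-yl]hexanoic acid | C=C(C)[C@H](CC=C(C)C)C[C@]1(CC=C(C)C)C(OC)=C([C@H](CCC)CC(=O)O)C(=O)C2=C1O[C@H](C)[C@H](C)C2=O
F2 | step 4 | (4R)-7-hydroxy-4-propyl-3,4-dihydro-2H-chromen-2-one | CCC[C@@H]1CC(=O)Oc2cc(O)ccc12
F3 | step 4 | (3R)-4,6-dihydroxy-3-propyl-2,3-dihydro-1H-inden-1-one | CCC[C@@H]1CC(=O)c2cc(O)cc(O)c12
F4 | step 12 | (S)-lavandulyllithium | C=C(C)[C@H](CC=C(C)C)C[Li]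
F5 | step 12 | (S)-lavandulyl pinacol boronate, 2-[(2S)-5-methyl-2-(prop-1-en-2-yl)hex-4-en-1-yl]-4,4,5,5-tetramethyl-1,3,2-dioxaborolane | C=C(C)[C@H](CC=C(C)C)CB1OC(C)(C)C(C)(C)O1
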